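## Structural features

The target is a single six-membered carbocycle, a cyclohex-1-ene whose C1 carries a methyl ester conjugated with the C1=C2 double bond; it is a fully acylated methyl shikimate. C3, C4 and C5 are three adjacent oxygen-bearing stereocentres (3R,4S,5R; O3 cis to O4, O4 trans to O5), and C6 is the only ring methylene. Each oxygen carries a different ester: acetate on the allylic C3, (R)-2-methylbutanoate on C4 and (S)-3-methylpentanoate on C5, so two further stereocentres sit in the side chains and are best bought. The fragile points are the esters on neighbouring oxygens, which migrate as soon as a neighbour is a free hydroxyl, the enolisable α-centre of the 2-methylbutanoyl group, and the ring itself, which can lose acyloxy groups by elimination toward an aromatic ester under base. The real difficulty is therefore not the ring but placing three different acyl groups without ambiguity on three contiguous secondary oxygens, together with the cis relation of C3 to C4. The key step uses the fact that C3 is an allylic carbinol bonded to the vinylic C2 of the ring alkene. The C2–C3 bond can thus be made from a vinyl–metal at C2 and an aldehyde at C3 with an organochromium reagent that ignores esters, so both chiral esters can be in place before the ring exists.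

## Logic of the disconnections

**15 to 14.** The O3–acetyl bond is cut first. O3 is the one oxygen that does not exist as a hydroxyl until the ring is closed, and acetate is the smallest and most mobile of the three acyl groups, so it belongs at the end. This leaves a diester with one free allylic hydroxyl. The forward step must acetylate with retention and faster than the O4 ester can shift to O3.

**14 to 13.** The ring bond C2–C3 is cut, C2 becoming a vinyl bromide and C3 an aldehyde. The ring and the C3 stereocentre disappear, and 13 is an open chain whose only backbone stereocentres are C4 and C5. The forward step needs the E bromide (bromine on the same side as C6), a metal that adds to an aldehyde but not to four esters, control of the aldehyde face by C4, and dilution.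

**13 to 12 to 11.** The C3 oxidation level is lowered and the O3–Si bond is cut. The aldehyde of 13 is flanked by an α- and a β-acyloxy group and should exist only briefly, so it is carried as a silyl ether in 11. The forward steps must free O3 without moving the C4 ester onto it and oxidise under non-basic conditions.

**11 to 9 and 10.** The O4–acyl bond is cut, which removes the second chiral acid. The forward acylation of a flanked secondary hydroxyl must not epimerise the α-centre of 10 and must outrun migration of the C5 ester.

**9 to 8 to 7.** The O3–Si bond and the two acetal C–O bonds are cut. The acetonide in 7 hides O3 and O4 together through all earlier steps; once it is removed, the primary/secondary difference in 8 tells them apart. The forward steps need acid hydrolysis that spares the esters and a silylation selective for the primary hydroxyl.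

**7 to 5.** The C2–Br bond is cut, leaving the plain 1,1-disubstituted acrylate of 5. This returns the vinyl halide to a group that a simple allylation reagent delivers. The forward bromination–dehydrobromination must lose HBr from the CH2Br carbon, not from C6, and give the E isomer.

**5 to 3 and 4.** The C5–O bond is cut. Forming it with inversion joins the first chiral acid and corrects C5 in one operation. The forward step needs a clean SN2 displacement without elimination to a dienoate.

**3 to 1 and 2.** The C5–C6 bond is cut. C4 comes unchanged from 1 and all six ring carbons are present after this one C–C bond formation. The forward addition must be anti-selective and must not lactonise the γ-hydroxy ester.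

## Other disconnections considered

**Alternative 1:** The cut removes C1–C2 and C5–C6 together and turns O5 into the oxygen of a furan.

- **Forward key step:** furan A1 and 3-acryloyl-1,3-oxazolidin-2-one A2 would undergo a Diels–Alder reaction under a cationic Cu(SbF6)2 complex of a tert-butyl bis(oxazoline) ligand at low temperature, giving the endo oxanorbornene A3. Exchange of the imide for the methyl ester and enolate β-elimination would open the bridge to the dienol A4. Its only hydroxyl is O5, which could be acylated with 4. Syn-dihydroxylation of C3=C4 with OsO4, anti to the O5 ester, would complete the oxygen pattern.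
- **In favour:** the ring and two C–C bonds arise in one catalytic enantioselective step, and the absolute configuration comes from a catalyst rather than from the chiral pool. O5 is singled out automatically. The cis relation of C3 and C4 is guaranteed by the syn-addition mechanism.
- **Against:** furan cycloadditions are reversible and selectivity can erode on warming. A4 is one dehydration away from an aromatic ester. Most seriously, O3 and O4 appear together as a cis diol, so the acetate and the 2-methylbutanoate would have to be placed by regioselective monoacylation of two secondary hydroxyls that exchange acyl groups easily, or by a protecting-group detour.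
- **Comparison:** on the C3/C4 relative configuration and on the number of steps to the bare ring the alternative is the better. On structure the chosen plan is stronger, because each of the three oxygens is revealed or acylated at a different moment. On mechanism the two are equal, both resting on established reaction types. On step economy the alternative would be shorter only if the monoacylation were selective; otherwise it is equal or longer.

**Alternative 2:** The cut is C1–C2 at the quinate oxidation level, with C1 a tertiary carbinol and C3 a ketone.

- **Forward key step:** catalytic Hg(OCOCF3)2 in aqueous acetone would hydrate the exocyclic enol ether of the pyranoid heptulosonate A5 (made from a hexose glycal). The ring would open to a methyl ketone and an α-keto ester, and an intramolecular aldol would close the carbocycle to the dehydroquinate A6.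
- **In favour:** the logic follows the biosynthesis. C4 and C5 come from the sugar without any inversion. O4 (PMB), O5 (TBS) and C3 (ketone) are all distinct, and the C3 ketone would direct the later dehydration to the C1=C2 alkene.
- **Against:** A6 is far from the target. It needs dehydration, a face-selective 1,2-reduction of an enone that aromatises readily, removal of two protecting groups and three acylations. The route to A5 from the sugar is itself long, and a mercury salt is used.
- **Comparison:** on differentiation of the three oxygens the alternative is the equal of the chosen plan. On the origin of C4/C5 it is slightly the better, since no Mitsunobu inversion is needed. On C3 both depend on substrate control, which is equal. On step economy the chosen plan is clearly better, because it closes the ring on a chain that already carries both chiral esters and the correct oxidation pattern.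

**Alternative 3:** The cut is C3–C4.

- **Forward key step:** SmI2 would couple the enal carbon C3 and the aldehyde carbon C4 of the dialdehyde A7 through a ketyl, giving the cis diol A8 and creating both carbinol centres and the ring at once.
- **In favour:** only one stereocentre (C5) has to be procured. Two are set in the ring closure, and the samarium-bridged ketyl pair favours the cis diol, with O4 expected trans to the C5 silyl ether.
- **Against:** the enal ketyl is an allylic radical and may couple through C1 or simply be reduced. A7 is a sensitive β-silyloxy dialdehyde. O3 and O4 again emerge together as a diol. C7 is at the alcohol level, so PMB removal, two oxidations and an esterification follow, and the silyl group must later be exchanged for the 3-methylpentanoate.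
- **Comparison:** on the C3/C4 relative configuration and on the number of stereocentres to be supplied the alternative is the better. On mechanism the radical closure is the less predictable in chemoselectivity. On structure and step economy the chosen plan is better, because the ester oxidation level and both chiral esters are present before ring closure and only one acetylation follows it.

Key step: step 9

Remarks on the chemistry.
- Ring numbering (C1 with CO2Me, C2 vinyl CH, C3 to C5 oxygenated, C6 methylene) is also used for the corresponding carbons of the open-chain compounds.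
- The structures were checked atom by atom against the target and are consistent. The only point needing care is nomenclature: 14 is (3R,4R,5R) and 15 is (3R,4S,5R) although no centre changes, because the CIP ranking at C4 changes when O3 is acetylated.
- Assumption: the zinc-mediated addition is taken to favour the anti adduct, the usual non-chelation outcome for this aldehyde.
- Design choices for the precursor: it is used as the pure E bromide, so no isomerisation of the vinyl–metal is relied on, and the aldehyde is made last and not stored.

## Route

Step 1
Reactants: 1 (R)-glyceraldehyde acetonide; 2 methyl 2-(bromomethyl)acrylate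
Product: 3 methyl (4S)-4-[(4R)-2,2-dimethyl-1,3-dioxolan-4-yl]-4-hydroxy-2-methylidenebutanoate
Conditions: Zn dust, sat. aq. NH4Cl/THF, 0 °C to rt
Reagents that add atoms: none
Why: Barbier-type allylation: zinc inserts into the allylic C–Br bond of 2 and the allylzinc adds to the aldehyde of 1; a non-chelated Felkin–Anh approach anti to the dioxolane C–O bond should favour the anti (4S) carbinol, which is separated from the minor syn epimer. C4 of the ring comes unchanged from 1, and the near-neutral medium should keep the γ-hydroxy ester from closing to the lactone.

Step 2
Reactants: 3 methyl (4S)-4-[(4R)-2,2-dimethyl-1,3-dioxolan-4-yl]-4-hydroxy-2-methylidenebutanoate; 4 (S)-3-methylpentanoic acid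
Product: 5 methyl (4R)-4-[(4R)-2,2-dimethyl-1,3-dioxolan-4-yl]-2-methylidene-4-{[(3S)-3-methylpentanoyl]oxy}butanoate
Conditions: PPh3, DIAD, THF, 0 °C to rt
Reagents that add atoms: none
Why: Mitsunobu esterification: the alcohol is activated as its oxyphosphonium ion and displaced by the carboxylate of 4 in an SN2 step, which inverts the carbinol to the configuration needed at ring C5 and installs the first chiral ester in the same operation. The stereocentre of 4 is β to the carboxyl and cannot epimerise.

Step 3
Reactants: 5 methyl (4R)-4-[(4R)-2,2-dimethyl-1,3-dioxolan-4-yl]-2-methylidene-4-{[(3S)-3-methylpentanoyl]oxy}butanoate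
Product: 7 methyl (2E,4R)-2-(bromomethylidene)-4-[(4R)-2,2-dimethyl-1,3-dioxolan-4-yl]-4-{[(3S)-3-methylpentanoyl]oxy}butanoate, via vicinal dibromide 6 (not isolated)
Conditions: Br2, CH2Cl2, 0 °C, dark; then DBU, 0 °C to rt
Reagents that add atoms: bromine, BrBr
Why: Electrophilic addition of bromine to the 1,1-disubstituted acrylate, then E2 dehydrobromination: with no α-hydrogen available, the base should remove the more acidic hydrogen of the CH2Br group anti to the tertiary bromide and give the conjugated β-bromoacrylate. The E isomer (bromine trans to the ester, cis to the chain) is the less congested and the thermodynamically preferred one; any Z isomer is removed by chromatography.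

Step 4
Reactants: 7 methyl (2E,4R)-2-(bromomethylidene)-4-[(4R)-2,2-dimethyl-1,3-dioxolan-4-yl]-4-{[(3S)-3-methylpentanoyl]oxy}butanoate
Product: 8 methyl (2E,4R,5R)-2-(bromomethylidene)-5,6-dihydroxy-4-{[(3S)-3-methylpentanoyl]oxy}hexanoate
Conditions: AcOH/H2O (4:1), 40 °C
Reagents that add atoms: none
Why: Acid-catalysed hydrolysis of a terminal isopropylidene acetal; the weakly acidic medium should leave both esters and the vinyl bromide untouched and is slow to promote acyl migration.

Step 5
Reactants: 8 methyl (2E,4R,5R)-2-(bromomethylidene)-5,6-dihydroxy-4-{[(3S)-3-methylpentanoyl]oxy}hexanoate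
Product: 9 methyl (2E,4R,5R)-2-(bromomethylidene)-6-[(tert-butyldimethylsilyl)oxy]-5-hydroxy-4-{[(3S)-3-methylpentanoyl]oxy}hexanoate
Conditions: TBSCl, imidazole, CH2Cl2, −10 to 0 °C
Reagents that add atoms: tert-butyldimethylsilyl chloride, CC(C)(C)[Si](C)(C)Cl
Why: Chemoselective silylation: the bulky silyl chloride reacts much faster at the primary hydroxyl (future C3) than at the flanked secondary hydroxyl (future C4), which stays free for the second chiral acid.

Step 6
Reactants: 9 methyl (2E,4R,5R)-2-(bromomethylidene)-6-[(tert-butyldimethylsilyl)oxy]-5-hydroxy-4-{[(3S)-3-methylpentanoyl]oxy}hexanoate; 10 (R)-2-methylbutanoic acid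
Product: 11 methyl (2E,4R,5R)-2-(bromomethylidene)-6-[(tert-butyldimethylsilyl)oxy]-5-{[(2R)-2-methylbutanoyl]oxy}-4-{[(3S)-3-methylpentanoyl]oxy}hexanoate
Conditions: DCC, DMAP (cat.), CH2Cl2, 0 °C to rt
Reagents that add atoms: none
Why: Steglich esterification through the O-acylisourea and the acylpyridinium ion; at low temperature with little DMAP the α-centre of 10 should not epimerise, and acylation of O4 should outrun migration of the neighbouring ester.

Step 7
Reactants: 11 methyl (2E,4R,5R)-2-(bromomethylidene)-6-[(tert-butyldimethylsilyl)oxy]-5-{[(2R)-2-methylbutanoyl]oxy}-4-{[(3S)-3-methylpentanoyl]oxy}hexanoate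
Product: 12 methyl (2E,4R,5R)-2-(bromomethylidene)-6-hydroxy-5-{[(2R)-2-methylbutanoyl]oxy}-4-{[(3S)-3-methylpentanoyl]oxy}hexanoate
Conditions: HF·pyridine, pyridine/THF, 0 °C
Reagents that add atoms: none
Why: Fluoride cleavage of the Si–O bond under buffered, weakly acidic conditions, chosen because basic fluoride sources would drive the C4 ester onto the freed primary oxygen; the esters and the vinyl bromide are inert to HF·pyridine.

Step 8
Reactants: 12 methyl (2E,4R,5R)-2-(bromomethylidene)-6-hydroxy-5-{[(2R)-2-methylbutanoyl]oxy}-4-{[(3S)-3-methylpentanoyl]oxy}hexanoate
Product: 13 methyl (2E,4R,5S)-2-(bromomethylidene)-5-{[(2R)-2-methylbutanoyl]oxy}-4-{[(3S)-3-methylpentanoyl]oxy}-6-oxohexanoate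
Conditions: Dess–Martin periodinane, CH2Cl2, 0 °C to rt; used at once
Reagents that add atoms: none
Why: Dess–Martin oxidation: ligand exchange at hypervalent iodine and internal deprotonation give the aldehyde under non-basic conditions, so the α-acyloxy centre C4 should not epimerise and the β-acyloxy group should not be eliminated. The descriptor of C4 changes from R to S only because the aldehyde carbon now outranks C5.

Step 9
Reactants: 13 methyl (2E,4R,5S)-2-(bromomethylidene)-5-{[(2R)-2-methylbutanoyl]oxy}-4-{[(3S)-3-methylpentanoyl]oxy}-6-oxohexanoate
Product: 14 methyl (3R,4R,5R)-3-hydroxy-4-{[(2R)-2-methylbutanoyl]oxy}-5-{[(3S)-3-methylpentanoyl]oxy}cyclohex-1-ene-1-carboxylate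
Conditions: CrCl2 (excess), NiCl2 (cat.), degassed DMF, rt, slow addition to about 0.005 M; aq. NH4Cl work-up at 0 °C
Reagents that add atoms: none
Why: CrCl2 reduces NiCl2 to zerovalent nickel, which inserts into the electron-poor C2–Br bond of 13; transmetalation to trivalent chromium frees the nickel and gives a vinylchromium dichloride that adds to the C3 aldehyde. This is the intramolecular Nozaki–Hiyama–Kishi reaction of an alkenyl halide with an aldehyde, the closest known type being the closure of β-halo enoate aldehydes to cyclic allylic alcohols. The one ring formed, the cyclohexene, closes in the 6-exo-trig mode at the aldehyde carbon, and the E geometry places C2 on the same side of the double bond as C6 so that the six atoms can meet without strain. The new C3 centre is controlled by the C4 acyloxy group: in the half-chair transition state O4 and O5 sit pseudo-equatorial, the C4–O bond lies anti to the forming C2–C3 bond (polar Felkin–Anh), and the aldehyde oxygen then points pseudo-axial, which leads to the 3,4-cis alcohol with the 3R configuration. The step needs selectivity for the aldehyde over four esters, which the low basicity and ester-inert character of the vinylchromium should secure, and it needs closure to beat intermolecular coupling, which slow addition at high dilution should secure. A cold, near-neutral work-up is chosen so that the C4 ester should not move to O3 once the chromium alkoxide is hydrolysed.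

Step 10
Reactants: 14 methyl (3R,4R,5R)-3-hydroxy-4-{[(2R)-2-methylbutanoyl]oxy}-5-{[(3S)-3-methylpentanoyl]oxy}cyclohex-1-ene-1-carboxylate
Product: 15 methyl (3R,4S,5R)-3-acetoxy-4-{[(2R)-2-methylbutanoyl]oxy}-5-{[(3S)-3-methylpentanoyl]oxy}cyclohex-1-ene-1-carboxylate
Conditions: Ac2O, pyridine, DMAP (cat.), CH2Cl2, 0 °C
Reagents that add atoms: acetic anhydride, CC(=O)OC(C)=O
Why: DMAP-catalysed acylation of the allylic alcohol with retention at C3; it is run on freshly isolated 14 so that acetylation precedes any shift of the C4 ester to O3.

## Compound list

1 | (R)-2,2-dimethyl-1,3-dioxolane-4-carbaldehyde ((R)-glyceraldehyde acetonide) | O=C[C@H]1COC(C)(C)O1 | starting material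
2 | methyl 2-(bromomethyl)acrylate | C=C(CBr)C(=O)OC | starting material
3 | methyl (4S)-4-[(4R)-2,2-dimethyl-1,3-dioxolan-4-yl]-4-hydroxy-2-methylidenebutanoate | C=C(C(=O)OC)C[C@H](O)[C@H]1COC(C)(C)O1 | intermediate
4 | (S)-3-methylpentanoic acid | CC[C@H](C)CC(=O)O | starting material
5 | methyl (4R)-4-[(4R)-2,2-dimethyl-1,3-dioxolan-4-yl]-2-methylidene-4-{[(3S)-3-methylpentanoyl]oxy}butanoate | C=C(C(=O)OC)C[C@@H](OC(=O)C[C@@H](C)CC)[C@H]1COC(C)(C)O1 | intermediate
6 | methyl (4R)-2-bromo-2-(bromomethyl)-4-[(4R)-2,2-dimethyl-1,3-dioxolan-4-yl]-4-{[(3S)-3-methylpentanoyl]oxy}butanoate, both C2 epimers, not isolated | COC(=O)C(Br)(CBr)C[C@@H](OC(=O)C[C@@H](C)CC)[C@H]1COC(C)(C)O1 | intermediate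
7 | methyl (2E,4R)-2-(bromomethylidene)-4-[(4R)-2,2-dimethyl-1,3-dioxolan-4-yl]-4-{[(3S)-3-methylpentanoyl]oxy}butanoate | CC1(C)OC[C@@H](O1)[C@H](OC(=O)C[C@@H](C)CC)C/C(C(=O)OC)=C\Br | intermediate
8 | methyl (2E,4R,5R)-2-(bromomethylidene)-5,6-dihydroxy-4-{[(3S)-3-methylpentanoyl]oxy}hexanoate | OC[C@@H](O)[C@H](OC(=O)C[C@@H](C)CC)C/C(C(=O)OC)=C\Br | intermediate
9 | methyl (2E,4R,5R)-2-(bromomethylidene)-6-[(tert-butyldimethylsilyl)oxy]-5-hydroxy-4-{[(3S)-3-methylpentanoyl]oxy}hexanoate | CC(C)(C)[Si](C)(C)OC[C@@H](O)[C@H](OC(=O)C[C@@H](C)CC)C/C(C(=O)OC)=C\Br | intermediate
10 | (R)-2-methylbutanoic acid | CC[C@@H](C)C(=O)O | starting material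
11 | methyl (2E,4R,5R)-2-(bromomethylidene)-6-[(tert-butyldimethylsilyl)oxy]-5-{[(2R)-2-methylbutanoyl]oxy}-4-{[(3S)-3-methylpentanoyl]oxy}hexanoate | CC(C)(C)[Si](C)(C)OC[C@@H](OC(=O)[C@H](C)CC)[C@H](OC(=O)C[C@@H](C)CC)C/C(C(=O)OC)=C\Br | intermediate
12 | methyl (2E,4R,5R)-2-(bromomethylidene)-6-hydroxy-5-{[(2R)-2-methylbutanoyl]oxy}-4-{[(3S)-3-methylpentanoyl]oxy}hexanoate | OC[C@@H](OC(=O)[C@H](C)CC)[C@H](OC(=O)C[C@@H](C)CC)C/C(C(=O)OC)=C\Br | intermediate
13 | methyl (2E,4R,5S)-2-(bromomethylidene)-5-{[(2R)-2-methylbutanoyl]oxy}-4-{[(3S)-3-methylpentanoyl]oxy}-6-oxohexanoate | O=C[C@@H](OC(=O)[C@H](C)CC)[C@H](OC(=O)C[C@@H](C)CC)C/C(C(=O)OC)=C\Br | intermediate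
14 | methyl (3R,4R,5R)-3-hydroxy-4-{[(2R)-2-methylbutanoyl]oxy}-5-{[(3S)-3-methylpentanoyl]oxy}cyclohex-1-ene-1-carboxylate | CC[C@H](C)CC(=O)O[C@@H]1CC(C(=O)OC)=C[C@@H](O)[C@H]1OC(=O)[C@H](C)CC | intermediate
15 | methyl (3R,4S,5R)-3-acetoxy-4-{[(2R)-2-methylbutanoyl]oxy}-5-{[(3S)-3-methylpentanoyl]oxy}cyclohex-1-ene-1-carboxylate | CC[C@H](C)CC(=O)O[C@@H]1CC(C(=O)OC)=C[C@@H](OC(C)=O)[C@H]1OC(=O)[C@H](C)CC | target

## Step count and risks

Total step count: 10. Longest linear sequence: 10 steps, from 1 to 15; 2, 4 and 10 enter as purchased.

**Step 9 (key step).** The most likely failure is poor facial selectivity at C3, because placing the aldehyde oxygen pseudo-equatorial is sterically easier than the Felkin arrangement. Also possible are slow insertion into the bromide with simple loss of bromine, and a shift of the C4 ester to O3 during work-up. The fallback sets out from 13. The same closure is run and the C3 epimer, methyl (3S,4R,5R)-3-hydroxy-4-{[(2R)-2-methylbutanoyl]oxy}-5-{[(3S)-3-methylpentanoyl]oxy}cyclohex-1-ene-1-carboxylate F1, is not acetylated with retention. It is instead treated with acetic acid under Mitsunobu conditions (PPh3, DIAD, AcOH, toluene, 0 °C), which should invert C3 and install the acetate in one operation. The route is rejoined at 15. Participation of the trans C4 ester is the point to watch there.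

**Step 3.** HBr may be lost toward C6, giving a rearranged allylic bromide, and E/Z control may be poor, because the base can choose between two kinds of β-hydrogen and two rotamers. The fallback sets out from 5. Ozonolysis (O3, CH2Cl2, −78 °C; Me2S) would cut the methylidene group to the α-keto ester methyl (4R)-4-[(4R)-2,2-dimethyl-1,3-dioxolan-4-yl]-4-{[(3S)-3-methylpentanoyl]oxy}-2-oxobutanoate F2. Wittig bromomethylenation with the ylide from (bromomethyl)triphenylphosphonium bromide and NaN(SiMe3)2 at −78 °C would then build the C=CHBr unit directly. The route is rejoined at 7 after removal of the Z isomer.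

**Step 2.** The activated alcohol may eliminate to the conjugated dienoate, or conversion may be incomplete because an aliphatic acid protonates the betaine less readily than an aromatic one. The fallback sets out from 3. The alcohol is converted with Tf2O and pyridine (CH2Cl2, −20 °C) into the triflate methyl (4S)-4-[(4R)-2,2-dimethyl-1,3-dioxolan-4-yl]-2-methylidene-4-[(trifluoromethylsulfonyl)oxy]butanoate F3. This is displaced with inversion by the carboxylate made from 4 and Cs2CO3 (18-crown-6, toluene, rt). The route is rejoined at 5.

**Step 7.** The C4 ester may migrate to the freed primary oxygen during or after desilylation, since a primary hydroxyl next to a secondary ester is the favoured resting place of the acyl group. The fallback sets out from 8 and never liberates 12. O3 is protected with TESCl/imidazole as methyl (2E,4R,5R)-2-(bromomethylidene)-5-hydroxy-4-{[(3S)-3-methylpentanoyl]oxy}-6-[(triethylsilyl)oxy]hexanoate F4. O4 is acylated with 10 (DCC, DMAP) to methyl (2E,4R,5R)-2-(bromomethylidene)-5-{[(2R)-2-methylbutanoyl]oxy}-4-{[(3S)-3-methylpentanoyl]oxy}-6-[(triethylsilyl)oxy]hexanoate F5. Swern conditions (oxalyl chloride, DMSO, CH2Cl2, −78 to −40 °C; iPr2NEt) are known to cleave a primary triethylsilyl ether and oxidise it in the same flask. The route is rejoined at 13.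

**Step 1.** Diastereoselection may be only modest and some lactonisation may occur, because the aqueous Barbier addition is not strongly face-selective and the product is a γ-hydroxy ester. The fallback sets out from 1 and 2 under the same conditions. The minor syn adduct, methyl (4R)-4-[(4R)-2,2-dimethyl-1,3-dioxolan-4-yl]-4-hydroxy-2-methylidenebutanoate F6, is also collected and esterified with 4 with retention (DCC, DMAP, CH2Cl2, 0 °C). Both diastereomers thus converge, and the route is rejoined at 5.

## Further compounds

F1 | step 9 | methyl (3S,4R,5R)-3-hydroxy-4-{[(2R)-2-methylbutanoyl]oxy}-5-{[(3S)-3-methylpentanoyl]oxy}cyclohex-1-ene-1-carboxylate (C3 epimer of 14) | CC[C@H](C)CC(=O)O[C@@H]1CC(C(=O)OC)=C[C@H](O)[C@H]1OC(=O)[C@H](C)CC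
F2 | step 3 | methyl (4R)-4-[(4R)-2,2-dimethyl-1,3-dioxolan-4-yl]-4-{[(3S)-3-methylpentanoyl]oxy}-2-oxobutanoate | COC(=O)C(=O)C[C@@H](OC(=O)C[C@@H](C)CC)[C@H]1COC(C)(C)O1
F3 | step 2 | methyl (4S)-4-[(4R)-2,2-dimethyl-1,3-dioxolan-4-yl]-2-methylidene-4-[(trifluoromethylsulfonyl)oxy]butanoate | C=C(C(=O)OC)C[C@H](OS(=O)(=O)C(F)(F)F)[C@H]1COC(C)(C)O1
F4 | step 7 | methyl (2E,4R,5R)-2-(bromomethylidene)-5-hydroxy-4-{[(3S)-3-methylpentanoyl]oxy}-6-[(triethylsilyl)oxy]hexanoate | CC[Si](CC)(CC)OC[C@@H](O)[C@H](OC(=O)C[C@@H](C)CC)C/C(C(=O)OC)=C\Br
F5 | step 7 | methyl (2E,4R,5R)-2-(bromomethylidene)-5-{[(2R)-2-methylbutanoyl]oxy}-4-{[(3S)-3-methylpentanoyl]oxy}-6-[(triethylsilyl)oxy]hexanoate | CC[Si](CC)(CC)OC[C@@H](OC(=O)[C@H](C)CC)[C@H](OC(=O)C[C@@H](C)CC)C/C(C(=O)OC)=C\Br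
F6 | step 1 | methyl (4R)-4-[(4R)-2,2-dimethyl-1,3-dioxolan-4-yl]-4-hydroxy-2-methylidenebutanoate (syn adduct) | C=C(C(=O)OC)C[C@@H](O)[C@H]1COC(C)(C)O1
A1 | alternative 1 | furan | c1ccoc1
A2 | alternative 1 | 3-acryloyl-1,3-oxazolidin-2-one | C=CC(=O)N1CCOC1=O
A3 | alternative 1 | 3-[(1R,2R,4R)-7-oxabicyclo[2.2.1]hept-5-ene-2-carbonyl]-1,3-oxazolidin-2-one (endo adduct) | O=C(N1CCOC1=O)[C@@H]2C[C@@H]3C=C[C@H]2O3
A4 | alternative 1 | methyl (5R)-5-hydroxycyclohexa-1,3-diene-1-carboxylate | O[C@@H]1CC(C(=O)OC)=CC=C1
A5 | alternative 2 | methyl 2-methoxy-5-[(4-methoxybenzyl)oxy]-4-[(tert-butyldimethylsilyl)oxy]-6-methylidenetetrahydropyran-2-carboxylate (pyranoid heptulosonate enol ether, anomeric centre left open, other centres as in A6) | C=C1[C@@H](OCc2ccc(OC)cc2)[C@H](O[Si](C)(C)C(C)(C)C)CC(OC)(C(=O)OC)O1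
A6 | alternative 2 | methyl 4-O-(4-methoxybenzyl)-5-O-(tert-butyldimethylsilyl)-3-dehydroquinate | O[C@@]1(C(=O)OC)CC(=O)[C@@H](OCc2ccc(OC)cc2)[C@H](O[Si](C)(C)C(C)(C)C)C1
A7 | alternative 3 | (2E,5R)-5-[(tert-butyldimethylsilyl)oxy]-3-{[(4-methoxybenzyl)oxy]methyl}hex-2-enedial | O=C/C=C(/COCc1ccc(OC)cc1)C[C@@H](O[Si](C)(C)C(C)(C)C)C=O
A8 | alternative 3 | cis-3,4-diol of 5-O-(tert-butyldimethylsilyl)-7-O-(4-methoxybenzyl)shikimyl alcohol, ring centres arranged as in shikimic acid | CC(C)(C)[Si](C)(C)O[C@@H]1CC(COCc2ccc(OC)cc2)=C[C@@H](O)[C@H]1O
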